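**Retrosynthetic overview**
1. The target comes from its heptakis(methoxymethyl) ether by one global unmasking at the end.
2. The cyclohexene is the last ring formed. It arises by a three-to-six ring expansion: rhodium C–C activation of an aryl/styrenyl vinylcyclopropane, then insertion of one aroyl-carbene carbon from a β-keto sulfoxonium ylide. This makes both bonds to the ketone-bearing carbon and fixes the C(Me)=CH position.
3. The cyclopropane is the second ring. It comes from enantioselective cyclopropanation of the terminal C=CH2 of a 5-(3-methylbutadienyl)-2-arylbenzofuran with a 2,4-dioxygenated aryldiazomethane.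
4. The benzofuran is the first ring. It comes from Sonogashira coupling and 5-endo-dig closure of 4,6-diiodoresorcinol with a 3,5-dioxygenated phenylacetylene. The diene is added by hydroboration and Suzuki coupling.
5. All four arenes come from resorcinol, and pieces of one to five carbons supply the rest.

Assumption: the SMILES is taken as drawn, that is the all-trans adduct, (1R,2R,6S) on the cyclohexene. C1 bears the ketone, C2 the benzofuranyl group, C3=C4(Me) is the alkene, and C6 bears the 2,4-dihydroxyphenyl group. Small carbon sources that end up in the skeleton are numbered as starting materials.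

**Step 1**
Reactants: 1 resorcinol
Product: 2 1,3-bis(methoxymethoxy)benzene
Conditions: NaH (2.2 equiv), MOMCl (2.2 equiv), DMF, 0 °C to rt
Reagents that add atoms: chloromethyl methyl ether, COCCl
Why: Williamson-type O-alkylation of the bis-phenoxide gives the bis-acetal, which tolerates all later bases and metals, directs the two lithiations and blocks the ortho positions in the borylation.

**Step 2**
Reactants: 2 1,3-bis(methoxymethoxy)benzene
Product: 4 1-iodo-3,5-bis(methoxymethoxy)benzene, via arylboronate 3 (not isolated)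
Conditions: [Ir(cod)(OMe)]2 (1.5 mol %), dtbpy (3 mol %), B2pin2 (1.0 equiv), THF, 80 °C; evaporate; CuI (10 mol %), 1,10-phenanthroline (20 mol %), KI (1.5 equiv), MeOH/H2O, air, 80 °C
Reagents that add atoms: bis(pinacolato)diboron, CC1(C)OB(OC1(C)C)B1OC(C)(C)C(C)(C)O1 (stays in 3 only); potassium iodide, [K+].[I-]
Why: Sterically controlled iridium-catalysed C–H borylation touches only the C–H meta to both OMOM groups, and the copper-catalysed aerobic iododeboronation replaces boron at the same carbon without electrophilic iodination of the activated ring positions.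

**Step 3**
Reactants: 4 1-iodo-3,5-bis(methoxymethoxy)benzene; 5 ethynyltrimethylsilane
Product: 6 {[3,5-bis(methoxymethoxy)phenyl]ethynyl}trimethylsilane
Conditions: PdCl2(PPh3)2 (2 mol %), CuI (4 mol %), Et3N, THF, rt
Reagents that add atoms: none
Why: Sonogashira coupling of an aryl iodide runs at room temperature and leaves the acetals and the silyl cap untouched.

**Step 4**
Reactants: 1 resorcinol
Product: 7 4,6-diiodobenzene-1,3-diol
Conditions: ICl (2.05 equiv), Et2O, 0 °C to rt
Reagents that add atoms: iodine monochloride, ClI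
Why: Electrophilic aromatic iodination under acidic conditions goes to the two equivalent positions that are ortho to one hydroxyl and para to the other, while the crowded position between the hydroxyls stays free.

**Step 5**
Reactants: 6 {[3,5-bis(methoxymethoxy)phenyl]ethynyl}trimethylsilane; 7 4,6-diiodobenzene-1,3-diol
Product: 10 2-[3,5-bis(methoxymethoxy)phenyl]-5-iodo-1-benzofuran-6-ol, via terminal alkyne 8 (not isolated), via alkynylphenol 9 (not isolated)
Conditions: 7 (2.5 equiv, excess recovered), CsF (1.2 equiv), PdCl2(PPh3)2 (3 mol %), CuI (5 mol %), Et3N, DMF, 60 °C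
Reagents that add atoms: none
Why: Fluoride frees the alkyne, Sonogashira coupling with an excess of the symmetric diiodide stops after one iodine, and the ortho-hydroxyl adds 5-endo-dig to the metal-activated alkyne (Castro–Stephens-type benzofuran synthesis), which leaves the second iodine at C5 next to the free 6-OH.

**Step 6**
Reactants: 10 2-[3,5-bis(methoxymethoxy)phenyl]-5-iodo-1-benzofuran-6-ol
Product: 11 2-[3,5-bis(methoxymethoxy)phenyl]-5-iodo-6-(methoxymethoxy)-1-benzofuran
Conditions: NaH (1.2 equiv), MOMCl (1.2 equiv), DMF, 0 °C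
Reagents that add atoms: chloromethyl methyl ether, COCCl
Why: Williamson-type O-alkylation masks the last free phenol so that it can neither add to the diene nor quench the later carbene-transfer steps.

**Step 7**
Reactants: 12 2-methylbut-1-en-3-yne; 11 2-[3,5-bis(methoxymethoxy)phenyl]-5-iodo-6-(methoxymethoxy)-1-benzofuran
Product: 14 2-[3,5-bis(methoxymethoxy)phenyl]-6-(methoxymethoxy)-5-[(1E)-3-methylbuta-1,3-dienyl]-1-benzofuran, via dienylboronate 13 (not isolated)
Conditions: HBpin (1.1 equiv), Cp2ZrHCl (5 mol %), Et3N (5 mol %), 60 °C; then 11, Pd(dppf)Cl2 (3 mol %), K3PO4 (aq), THF, 50 °C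
Reagents that add atoms: pinacolborane, CC1(C)OBOC1(C)C (stays in 13 only)
Why: Zirconium-catalysed syn hydroboration of the terminal alkyne gives the E-dienylboronate, and Suzuki–Miyaura coupling with the aryl iodide keeps that geometry.

**Step 8**
Reactants: 1 resorcinol; 15 N,N-dimethylformamide
Product: 18 2,4-dihydroxybenzaldehyde, via chloroiminium salt 16 (not isolated), via aryl iminium salt 17 (not isolated)
Conditions: POCl3 (1.2 equiv), MeCN, −15 °C to rt; then H2O, 50 °C
Reagents that add atoms: phosphoryl chloride, O=P(Cl)(Cl)Cl (stays in 16 and 17 only); water, O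
Why: Vilsmeier–Haack formylation attacks the most nucleophilic ring position (para to one hydroxyl and ortho to the other), and hydrolysis of the precipitated iminium salt gives the aldehyde.

**Step 9**
Reactants: 18 2,4-dihydroxybenzaldehyde
Product: 19 2,4-bis(methoxymethoxy)benzaldehyde
Conditions: NaH (2.3 equiv), MOMCl (2.3 equiv), DMF, 0 °C to rt
Reagents that add atoms: chloromethyl methyl ether, COCCl
Why: Williamson-type O-alkylation with a strong base also captures the hydrogen-bonded ortho-hydroxyl and gives the fully masked aldehyde.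

**Step 10**
Reactants: 19 2,4-bis(methoxymethoxy)benzaldehyde; 14 2-[3,5-bis(methoxymethoxy)phenyl]-6-(methoxymethoxy)-5-[(1E)-3-methylbuta-1,3-dienyl]-1-benzofuran
Product: 22 5-{(E)-2-[(1R,2S)-2-[2,4-bis(methoxymethoxy)phenyl]-1-methylcyclopropyl]ethenyl}-2-[3,5-bis(methoxymethoxy)phenyl]-6-(methoxymethoxy)-1-benzofuran, via tosylhydrazone 20 (not isolated), via aryldiazomethane 21 (not isolated)
Conditions: 19 (1.5 equiv), TsNHNH2 (1.5 equiv), MeOH, rt, 2 h; then 14, Cs2CO3 (3 equiv), [Co(3,5-DitBu-ChenPhyrin)] (5 mol %, the enantiomer that gives 1R,2S), MeOH/toluene, 40 °C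
Reagents that add atoms: 4-methylbenzenesulfonohydrazide, Cc1ccc(cc1)S(=O)(=O)NN (stays in 20 and 21 only)
Why: Bamford–Stevens release of the donor diazo compound feeds a divalent-cobalt metalloradical cyclopropanation in which the cobalt-bound benzyl radical adds to the unhindered CH2 terminus of the diene and the resulting allyl radical closes 3-exo on the same carbon, the chiral porphyrin pocket setting both new stereocentres as (1R,2S) with the aryl group trans to the alkenyl group.

**Step 11**
Reactants: 2 1,3-bis(methoxymethoxy)benzene; 23 1-bromo-3-methylbut-2-ene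
Product: 25 1,3-bis(methoxymethoxy)-2-(3-methylbut-2-enyl)benzene, via aryllithium 24 (not isolated)
Conditions: n-BuLi (1.1 equiv), THF, 0 °C, 1 h; CuI (10 mol %), 23, −78 °C to rt
Reagents that add atoms: n-butyllithium, [Li]CCCC (lithium stays in 24 only)
Why: Directed ortho-metalation removes the proton flanked by both OMOM groups, and copper-catalysed SN2 allylation with prenyl bromide installs the side chain regiospecifically.

**Step 12**
Reactants: 25 1,3-bis(methoxymethoxy)-2-(3-methylbut-2-enyl)benzene; 26 methyl chloroformate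
Product: 28 methyl 2,4-bis(methoxymethoxy)-3-(3-methylbut-2-enyl)benzoate, via aryllithium 27 (not isolated)
Conditions: n-BuLi (1.1 equiv), TMEDA (1.1 equiv), THF, −20 to 0 °C; cannulate into 26 (3 equiv), THF, −78 °C
Reagents that add atoms: n-butyllithium, [Li]CCCC (lithium stays in 27 only)
Why: A second directed ortho-metalation is steered by the OMOM group to the adjacent ring C–H (complex-induced proximity outruns benzylic deprotonation at low temperature), and inverse addition to the chloroformate stops at the ester.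

**Step 13**
Reactants: 28 methyl 2,4-bis(methoxymethoxy)-3-(3-methylbut-2-enyl)benzoate; 29 trimethylsulfoxonium iodide
Product: 31 1-[2,4-bis(methoxymethoxy)-3-(3-methylbut-2-enyl)phenyl]-2-[dimethyl(oxo)-λ6-sulfanylidene]ethanone, via sulfoxonium methylide 30 (not isolated)
Conditions: 29 (3 equiv), KOtBu (3 equiv), THF, reflux, 2 h; then 28, reflux
Reagents that add atoms: none
Why: Acylation of the Corey–Chaykovsky methylide by the ester followed by proton loss gives the stabilised, bench-stable β-keto sulfoxonium ylide, a non-explosive carbene source.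

**Step 14**
Reactants: 22 vinylcyclopropane (1R,2S); 31 β-keto sulfoxonium ylide
Product: 32 [(1R,2R,6S)-6-[2,4-bis(methoxymethoxy)phenyl]-2-{2-[3,5-bis(methoxymethoxy)phenyl]-6-(methoxymethoxy)-1-benzofuran-5-yl}-4-methylcyclohex-3-en-1-yl][2,4-bis(methoxymethoxy)-3-(3-methylbut-2-enyl)phenyl]methanone
Conditions: [Rh(dppp)]SbF6 (10 mol %), 31 (1.5 equiv, added over 4 h), 1,2-dichloroethane, 70 °C; then DBU (0.3 equiv), 40 °C
Reagents that add atoms: none
Why: Proposed new method: a three-to-six ring expansion in which cationic monovalent rhodium binds the styrenyl alkene of 22 and inserts into the adjacent, weakest cyclopropane bond (quaternary allylic carbon to benzylic carbon, activated by the electron-rich aryl group) to give a σ-benzyl/π-allyl trivalent rhodacyclohexene, the nucleophilic ylide carbon of 31 then attacks rhodium and loses DMSO to give a rhodium acyl-carbene, and migratory insertion of the benzylic carbon (retention) followed by reductive elimination at the aryl-bearing allyl terminus on the metal-bound face closes the cyclohexene and leaves the C(Me)=CH double bond exactly where the allyl unit was; the aryl-bearing stereocentre of 22 is carried over unchanged as C6, suprafacial bond formation on the trans,E-configured substrate places the benzofuranyl group at C2 cis to it, and DBU equilibrates the acidic ketone α-carbon C1 to the all-equatorial (1R,2R,6S) isomer; the closest known reaction types are the rhodium-catalysed carbonylative five-plus-one ring expansion of vinylcyclopropanes, its dinickel variant with vinylidenes, formal carbene insertion into C–C bonds through rhodium β-carbon elimination, and the acylmethylation of trivalent rhodacycles by sulfoxonium ylides.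

**Step 15**
Reactants: 32 heptakis(methoxymethyl) ether of the target
Product: 33 [(1R,2R,6S)-6-(2,4-dihydroxyphenyl)-2-[2-(3,5-dihydroxyphenyl)-6-hydroxy-1-benzofuran-5-yl]-4-methylcyclohex-3-en-1-yl][2,4-dihydroxy-3-(3-methylbut-2-enyl)phenyl]methanone (CNP0150120.1)
Conditions: HCl (1.25 M in MeOH), THF, 30 °C
Reagents that add atoms: none
Why: Acid-catalysed transacetalisation to dimethoxymethane frees all seven phenols under conditions used for prenylated polyphenols, no stereocentre is touched, and the α-carbon already sits in its thermodynamic configuration.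

**Compound list**
1 | resorcinol | Oc1cccc(O)c1 | starting material
2 | 1,3-bis(methoxymethoxy)benzene | COCOc1cccc(OCOC)c1 | intermediate
3 | 2-[3,5-bis(methoxymethoxy)phenyl]-4,4,5,5-tetramethyl-1,3,2-dioxaborolane | COCOc1cc(OCOC)cc(c1)B1OC(C)(C)C(C)(C)O1 | intermediate
4 | 1-iodo-3,5-bis(methoxymethoxy)benzene | COCOc1cc(I)cc(OCOC)c1 | intermediate
5 | ethynyltrimethylsilane | C#C[Si](C)(C)C | starting material
6 | {[3,5-bis(methoxymethoxy)phenyl]ethynyl}trimethylsilane | COCOc1cc(OCOC)cc(c1)C#C[Si](C)(C)C | intermediate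
7 | 4,6-diiodobenzene-1,3-diol | Oc1cc(O)c(I)cc1I | intermediate
8 | 1-ethynyl-3,5-bis(methoxymethoxy)benzene | C#Cc1cc(OCOC)cc(OCOC)c1 | intermediate
9 | 4-{[3,5-bis(methoxymethoxy)phenyl]ethynyl}-6-iodobenzene-1,3-diol | COCOc1cc(OCOC)cc(c1)C#Cc1cc(I)c(O)cc1O | intermediate
10 | 2-[3,5-bis(methoxymethoxy)phenyl]-5-iodo-1-benzofuran-6-ol | COCOc1cc(OCOC)cc(c1)-c1cc2cc(I)c(O)cc2o1 | intermediate
11 | 2-[3,5-bis(methoxymethoxy)phenyl]-5-iodo-6-(methoxymethoxy)-1-benzofuran | COCOc1cc(OCOC)cc(c1)-c1cc2cc(I)c(OCOC)cc2o1 | intermediate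
12 | 2-methylbut-1-en-3-yne | C=C(C)C#C | starting material
13 | 4,4,5,5-tetramethyl-2-[(1E)-3-methylbuta-1,3-dienyl]-1,3,2-dioxaborolane | CC(=C)/C=C/B1OC(C)(C)C(C)(C)O1 | intermediate
14 | 2-[3,5-bis(methoxymethoxy)phenyl]-6-(methoxymethoxy)-5-[(1E)-3-methylbuta-1,3-dienyl]-1-benzofuran | CC(=C)/C=C/c1cc2cc(oc2cc1OCOC)-c1cc(OCOC)cc(OCOC)c1 | intermediate
15 | N,N-dimethylformamide | CN(C)C=O | starting material
16 | (chloromethylidene)dimethylammonium dichlorophosphate | C[N+](C)=CCl.[O-]P(=O)(Cl)Cl | intermediate
17 | [(2,4-dihydroxyphenyl)methylidene]dimethylammonium dichlorophosphate | C[N+](C)=Cc1ccc(O)cc1O.[O-]P(=O)(Cl)Cl | intermediate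
18 | 2,4-dihydroxybenzaldehyde | O=Cc1ccc(O)cc1O | intermediate
19 | 2,4-bis(methoxymethoxy)benzaldehyde | COCOc1ccc(C=O)c(OCOC)c1 | intermediate
20 | (E)-tosylhydrazone of 19 | COCOc1ccc(/C=N/NS(=O)(=O)c2ccc(C)cc2)c(OCOC)c1 | intermediate
21 | 1-(diazomethyl)-2,4-bis(methoxymethoxy)benzene | COCOc1ccc(C=[N+]=[N-])c(OCOC)c1 | intermediate
22 | (1R,2S)-vinylcyclopropane, aryl trans to the E-styrenyl group, methyl on the alkenyl-bearing carbon | C[C@]1(/C=C/c2cc3cc(oc3cc2OCOC)-c2cc(OCOC)cc(OCOC)c2)C[C@@H]1c1ccc(OCOC)cc1OCOC | intermediate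
23 | 1-bromo-3-methylbut-2-ene (prenyl bromide) | CC(C)=CCBr | starting material
24 | [2,6-bis(methoxymethoxy)phenyl]lithium | [Li]c1c(OCOC)cccc1OCOC | intermediate
25 | 1,3-bis(methoxymethoxy)-2-(3-methylbut-2-enyl)benzene | CC(C)=CCc1c(OCOC)cccc1OCOC | intermediate
26 | methyl chloroformate | COC(=O)Cl | starting material
27 | [2,4-bis(methoxymethoxy)-3-(3-methylbut-2-enyl)phenyl]lithium | [Li]c1ccc(OCOC)c(CC=C(C)C)c1OCOC | intermediate
28 | methyl 2,4-bis(methoxymethoxy)-3-(3-methylbut-2-enyl)benzoate | COC(=O)c1ccc(OCOC)c(CC=C(C)C)c1OCOC | intermediate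
29 | trimethylsulfoxonium iodide | C[S+](C)(C)=O.[I-] | starting material
30 | dimethylsulfoxonium methylide | C=S(C)(C)=O | intermediate
31 | β-keto sulfoxonium ylide of the prenylated aryl ketone | CC(C)=CCc1c(OCOC)ccc(C(=O)C=S(C)(C)=O)c1OCOC | intermediate
32 | (1R,2R,6S)-heptakis(methoxymethyl) ether of the target | CC(C)=CCc1c(OCOC)ccc(C(=O)[C@@H]2[C@@H](c3ccc(OCOC)cc3OCOC)CC(C)=C[C@H]2c2cc3cc(-c4cc(OCOC)cc(OCOC)c4)oc3cc2OCOC)c1OCOC | intermediate
33 | CNP0150120.1, all-trans (1R,2R,6S) | CC(C)=CCc1c(O)ccc(C(=O)[C@@H]2[C@@H](c3ccc(O)cc3O)CC(C)=C[C@H]2c2cc3cc(-c4cc(O)cc(O)c4)oc3cc2O)c1O | target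

**Totals**
- Total step count: 15.
- Longest linear sequence: 9 steps (steps 1, 2, 3, 5, 6, 7, 10, 14, 15).

**Steps most likely to fail**

Step 14 (the proposed new step). Rhodium may open the less hindered cyclopropane bond. The rhodacycle may collapse directly to a cyclopentene. The carbene may be lost to the neighbouring OMOM oxygen. The fallback keeps the ring-expansion logic but uses only known reactions; it sets out from 22 (and 25) and comes back at 32. The known rhodium-catalysed carbonylative ring expansion of vinylcyclopropanes (CO 0.2 atm, [Rh(dppp)]SbF6, 1,2-dichloroethane, 80 °C) converts 22 into the β,γ-unsaturated 2,6-diarylcyclohexenone F1. Wittig methoxymethylenation with Ph3P=CHOMe gives the enol ether F2. PPTS in wet acetone followed by DBU gives the all-trans cyclohexenecarbaldehyde F3. Addition of aryllithium 27, made from 25 as in step 12, gives the benzylic carbinol F4. Dess–Martin oxidation then delivers 32.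

Step 10. The electron-rich, ortho-substituted diazo compound may dimerise to azine or stilbene. The trans/cis ratio and ee on this large diene are untested, and the cis isomer would lead to the wrong C2/C6 relationship in step 14. The fallback builds the cyclopropane from an alkene of fixed geometry; it sets out from 19 and 11, makes step 7 unnecessary, and comes back at 22.
- Wittig reaction of 19 with ethyl 2-(triphenylphosphoranylidene)propanoate gives the E-enoate F5.
- i-Bu2AlH reduction gives the E-allylic alcohol F6.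
- Charette asymmetric cyclopropanation (Zn(CH2I)2 and the tartramide-derived butyl dioxaborolane) gives the cyclopropylmethanol F7, with aryl and CH2OH trans by stereospecificity.
- Dess–Martin oxidation gives the cyclopropanecarbaldehyde F8.
- The Ohira–Bestmann reagent (K2CO3, MeOH) gives the ethynylcyclopropane F9.
- HBpin with Cp2ZrHCl gives the E-alkenylboronate F10.
- Suzuki–Miyaura coupling with 11 (Pd(dppf)Cl2, K3PO4) gives 22.

Step 15. Seven acetals must fall under protic acid while free phenols sit next to the prenyl group and the ring alkene, so chroman formation is the danger. The fallback avoids having free phenol and acid present together; it sets out from 32 and comes back at 33. TESOTf with 2,2'-bipyridyl in MeCN exchanges the aryl MOM ethers directly for silyl ethers, giving the isolable heptakis(triethylsilyl) ether F11. Buffered fluoride (Bu4NF/AcOH, THF, 0 °C) then releases 33 under essentially neutral conditions.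

**Further compounds**
F1 | step 14 | (2S,6R)-6-[2,4-bis(methoxymethoxy)phenyl]-2-(protected benzofuran-5-yl)-4-methylcyclohex-3-en-1-one | O=C1[C@@H](c2ccc(OCOC)cc2OCOC)CC(C)=C[C@H]1c1cc2cc(-c3cc(OCOC)cc(OCOC)c3)oc2cc1OCOC
F2 | step 14 | methoxymethylidene enol ether of F1 | COC=C1[C@@H](c2ccc(OCOC)cc2OCOC)CC(C)=C[C@H]1c1cc2cc(-c3cc(OCOC)cc(OCOC)c3)oc2cc1OCOC
F3 | step 14 | all-trans (1R,2R,6S)-cyclohex-3-ene-1-carbaldehyde | O=C[C@@H]1[C@@H](c2ccc(OCOC)cc2OCOC)CC(C)=C[C@H]1c1cc2cc(-c3cc(OCOC)cc(OCOC)c3)oc2cc1OCOC
F4 | step 14 | benzylic carbinol (epimers at the carbinol carbon) | CC(C)=CCc1c(OCOC)ccc(C(O)[C@@H]2[C@@H](c3ccc(OCOC)cc3OCOC)CC(C)=C[C@H]2c2cc3cc(-c4cc(OCOC)cc(OCOC)c4)oc3cc2OCOC)c1OCOC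
F5 | step 10 | ethyl (E)-3-[2,4-bis(methoxymethoxy)phenyl]-2-methylprop-2-enoate | CCOC(=O)/C(C)=C/c1ccc(OCOC)cc1OCOC
F6 | step 10 | (E)-3-[2,4-bis(methoxymethoxy)phenyl]-2-methylprop-2-en-1-ol | OC/C(C)=C/c1ccc(OCOC)cc1OCOC
F7 | step 10 | {2-[2,4-bis(methoxymethoxy)phenyl]-1-methylcyclopropyl}methanol, aryl trans to CH2OH, same spatial arrangement as 22 | C[C@]1(CO)C[C@@H]1c1ccc(OCOC)cc1OCOC
F8 | step 10 | 2-[2,4-bis(methoxymethoxy)phenyl]-1-methylcyclopropane-1-carbaldehyde | C[C@]1(C=O)C[C@@H]1c1ccc(OCOC)cc1OCOC
F9 | step 10 | 1-ethynyl-1-methyl-2-[2,4-bis(methoxymethoxy)phenyl]cyclopropane | C[C@]1(C#C)C[C@@H]1c1ccc(OCOC)cc1OCOC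
F10 | step 10 | (E)-2-(cyclopropyl)ethenylboronic acid pinacol ester | C[C@]1(/C=C/B2OC(C)(C)C(C)(C)O2)C[C@@H]1c1ccc(OCOC)cc1OCOC
F11 | step 15 | (1R,2R,6S)-heptakis(triethylsilyl) ether of the target | CC(C)=CCc1c(O[Si](CC)(CC)CC)ccc(C(=O)[C@@H]2[C@@H](c3ccc(O[Si](CC)(CC)CC)cc3O[Si](CC)(CC)CC)CC(C)=C[C@H]2c2cc3cc(-c4cc(O[Si](CC)(CC)CC)cc(O[Si](CC)(CC)CC)c4)oc3cc2O[Si](CC)(CC)CC)c1O[Si](CC)(CC)CC
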